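Ring B carries three adjacent oxygens (C2', C3', C4') between carbon-bearing C1' and C5', so it is the dehydrogenated form of a 2-alkoxycyclohexane-1,3-dione; the route exploits exactly this. The ring is cut at C5'–C6' and C3'–C4'. In one flask a silyl ketene acetal, which already holds the quaternary carbon of the 2-methylbut-3-en-2-yl group, adds to an alkoxymethyl vinyl ketone, and alkoxide then closes the six-membered dione. Both precursors are small and acyclic. Aromatisation, 2'-O-methylation and C1' bromination follow; an enantioselective conjunctive coupling joins ring B, vinylboron and ring A and sets C3, and C–O coupling closes ring C.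

Key step: step 5

Assumption: the (Sp,Sp) enantiomer of the ferrocenyl bisphosphine in step 11 is expected, by analogy with simple aryl/aryl conjunctive couplings, to give the (R)-boronic ester; its mirror image is equally available should the sense of induction prove opposite.

Step 1
Reactants: 1 methyl 3,3-dimethylpent-4-enoate
Product: 2 [(1-methoxy-3,3-dimethylpenta-1,4-dien-1-yl)oxy]trimethylsilane (methyl trimethylsilyl ketene acetal of 1; either alkene geometry serves)
Conditions: LiN(i-Pr)2 (1.1 equiv), THF, −78 °C; TMSCl (1.2 equiv), −78 °C → rt; pentane, filtration, distillation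
Reagents that add atoms: chlorotrimethylsilane (TMSCl), C[Si](C)(C)Cl
Why: Kinetic ester deprotonation followed by O-silylation (silyl ketene acetal formation) is routine, and the quaternary carbon next to the nucleophilic carbon disfavours C-silylation.

Step 2
Reactants: 3 methyl glycolate
Product: 4 methyl 2-(methoxymethoxy)acetate
Conditions: MOMCl (1.2 equiv), i-Pr2NEt (1.5 equiv), CH2Cl2, 0 °C → rt
Reagents that add atoms: chloromethyl methyl ether (MOMCl), COCCl
Why: MOM protection (O-alkylation of a primary alcohol by a reactive α-chloro ether under amine base) leaves the ester untouched.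

Step 3
Reactants: 4 methyl 2-(methoxymethoxy)acetate
Product: 5 N-methoxy-2-(methoxymethoxy)-N-methylacetamide
Conditions: MeNH(OMe)·HCl (1.5 equiv), i-PrMgCl (3.0 equiv), THF, −20 → 0 °C; aq. NH4Cl
Reagents that add atoms: N,O-dimethylhydroxylamine hydrochloride, CNOC.Cl
Why: Weinreb amide synthesis by aminolysis with the magnesium amide is fast at low temperature on an unhindered α-alkoxy ester.

Step 4
Reactants: 5 N-methoxy-2-(methoxymethoxy)-N-methylacetamide
Product: 6 1-(methoxymethoxy)but-3-en-2-one
Conditions: CH2=CHMgBr (1.2 equiv), THF, −78 → 0 °C; inverse quench into cold 1 M HCl; used promptly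
Reagents that add atoms: vinylmagnesium bromide, C=C[Mg]Br
Why: Weinreb ketone synthesis: chelation by the N-methoxy group prevents collapse before the quench, so only one vinyl group is delivered, and the inverse acidic quench protonates the released amine before it can add to the enone.

Step 5
Reactants: 2 methyl trimethylsilyl ketene acetal of 1; 6 1-(methoxymethoxy)but-3-en-2-one
Product: 9 2-(methoxymethoxy)-4-(2-methylbut-3-en-2-yl)cyclohexane-1,3-dione, via silyl enol ether 7 (not isolated), via keto ester 8 (not isolated)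
Conditions: 6 added slowly to 2 (1.2 equiv), [(Me2N)3S][Me3SiF2] (5 mol %), THF, −78 → −20 °C; then KOt-Bu (2.2 equiv), t-BuOH, THF, 0 °C → rt; cold 1 M HCl to pH 4
Reagents that add atoms: none
Why: The fluorosilicate catalyst activates 2 at silicon so that its carbon C5' attacks the unsubstituted terminus C6' of 6 (Lewis-base-catalysed Mukaiyama–Michael addition) and silyl transfer gives 7; no Lewis acid is present, so the formaldehyde acetal of the MOM group cannot ionise and capture 2. tert-Butoxide strips the silyl group, the ketone enolates of 8 equilibrate by proton transfer, and the C3' enolate attacks the ester carbon C4' (Dieckmann condensation), the closest known reaction type being the Michael–Claisen annulation of ester enolate equivalents with vinyl ketones to cyclohexane-1,3-diones. The single ring closes in a 6-(enolendo)-exo-trig mode, and loss of methoxide followed by deprotonation of the β-diketone at C3' makes the closure irreversible. C5' (and C3' in the keto tautomer) arise without control, which is harmless because both become sp2 in step 6. The selectivities needed are 1,4 over 1,2 attack, secured by the soft and bulky silyl nucleophile and the open CH2 terminus of 6, and closure through the C3' rather than the C1' enolate, secured by ring size because the C1' enolate could only form a four-membered ring. Slow addition of 6 to a slight excess of 2 keeps 7 from adding to further vinyl ketone.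

Step 6
Reactants: 9 2-(methoxymethoxy)-4-(2-methylbut-3-en-2-yl)cyclohexane-1,3-dione
Product: 12 2-(methoxymethoxy)-4-(2-methylbut-3-en-2-yl)benzene-1,3-diol, via bis(silyloxy)diene 10 (not isolated), via bis(silyl) aryl ether 11 (not isolated)
Conditions: LiN(i-Pr)2 (2.3 equiv), DMPU, THF, −78 → −20 °C; TMSCl (3 equiv), −78 °C → rt; pentane filtration; DDQ (1.05 equiv), 2,6-lutidine, toluene, 0 °C → rt; MeOH, citric acid (cat.), rt, under Ar
Reagents that add atoms: none
Why: Double enolisation and O-silylation give a cyclohexa-1,3-diene that DDQ aromatises by hydride abstraction at C6' (the cation is stabilised by both silyloxy groups) and proton loss from C5' (dehydrogenation of a silyl dienol ether), which spares the monosubstituted alkene and the MOM acetal where Pd/C or halogen-based aromatisation would not, and methanolysis then frees both phenols.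

Step 7
Reactants: 12 2-(methoxymethoxy)-4-(2-methylbut-3-en-2-yl)benzene-1,3-diol
Product: 13 3-methoxy-2-(methoxymethoxy)-6-(2-methylbut-3-en-2-yl)phenol
Conditions: MeI (1.0 equiv), K2CO3 (1.1 equiv), acetone, rt, under Ar
Reagents that add atoms: iodomethane (MeI), CI
Why: Williamson ether synthesis with one equivalent of electrophile: the 4'-oxygen is walled in by the tert-alkyl group at C5' and the OMOM group at C3', so the open 2'-phenoxide should take the methyl group.

Step 8
Reactants: 13 3-methoxy-2-(methoxymethoxy)-6-(2-methylbut-3-en-2-yl)phenol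
Product: 14 4-bromo-3-methoxy-2-(methoxymethoxy)-6-(2-methylbut-3-en-2-yl)phenol
Conditions: NBS (1.0 equiv), MeCN, −20 → 0 °C, dark
Reagents that add atoms: N-bromosuccinimide (NBS), O=C1CCC(=O)N1Br
Why: Electrophilic aromatic bromination: C1' is para to the free 4'-OH and ortho to 2'-OMe whereas C6' is meta to both and flanked by the tert-alkyl group, and the strongly activated ring should outrun the unactivated vinyl group at low temperature.

Step 9
Reactants: 14 4-bromo-3-methoxy-2-(methoxymethoxy)-6-(2-methylbut-3-en-2-yl)phenol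
Product: 15 1-bromo-2-methoxy-3,4-bis(methoxymethoxy)-5-(2-methylbut-3-en-2-yl)benzene
Conditions: NaH (1.3 equiv), DMF–THF, 0 °C; MOMCl (1.3 equiv), 0 °C → rt
Reagents that add atoms: chloromethyl methyl ether (MOMCl), COCCl
Why: MOM protection of the sodium phenoxide: the small and very reactive α-chloro ether still reaches the hindered oxygen, and the product has no acidic proton left for the organolithium step.

Step 10
Reactants: 16 4-bromo-3-chlorophenol
Product: 17 1-bromo-2-chloro-4-(methoxymethoxy)benzene
Conditions: NaH (1.2 equiv), THF, 0 °C; MOMCl (1.2 equiv), 0 °C → rt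
Reagents that add atoms: chloromethyl methyl ether (MOMCl), COCCl
Why: MOM protection of an unhindered phenoxide gives ring A with Br at the future C4a, Cl at the future C8a and the same acid-labile group as ring B.

Step 11
Reactants: 15 1-bromo-2-methoxy-3,4-bis(methoxymethoxy)-5-(2-methylbut-3-en-2-yl)benzene; 18 vinylboronic acid pinacol ester; 17 1-bromo-2-chloro-4-(methoxymethoxy)benzene
Product: 21 2-{(1R)-2-[2-chloro-4-(methoxymethoxy)phenyl]-1-[2-methoxy-3,4-bis(methoxymethoxy)-5-(2-methylbut-3-en-2-yl)phenyl]ethyl}-4,4,5,5-tetramethyl-1,3,2-dioxaborolane, via aryllithium 19 (not isolated), via vinylboronate complex 20 (not isolated)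
Conditions: 15, t-BuLi (2.0 equiv), Et2O, −78 °C; 18 (1.0 equiv), −78 °C → rt; solvent change to THF; 17 (1.1 equiv), KOTf (KOSO2CF3, 2.0 equiv), Pd(OAc)2 (2 mol %), (Sp,Sp)-1,1'-bis[bis(3,5-dimethylphenyl)phosphino]-2,2'-bis[(R)-α-(dimethylamino)benzyl]ferrocene (2.4 mol %), 60 °C
Reagents that add atoms: none
Why: Enantioselective conjunctive cross-coupling: bromine–lithium exchange and addition to 18 give the four-coordinate boronate 20, the aryl complex of divalent palladium formed from 17 (kept cationic by bromide scavenging with KOTf) binds its vinyl group and triggers a 1,2-metallate shift of the ring B aryl from boron to the internal carbon, reductive elimination forges C4–C4a, and the C2-symmetric bisphosphine selects the alkene face so that C3 is set as (R), while the aryl chloride and the hindered vinyl group stay untouched.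

Step 12
Reactants: 21 (R)-secondary pinacol boronic ester
Product: 24 (2R)-3-[2-chloro-4-(methoxymethoxy)phenyl]-2-[2-methoxy-3,4-bis(methoxymethoxy)-5-(2-methylbut-3-en-2-yl)phenyl]propan-1-ol, via chloromethylboronate complex 22 (not isolated), via primary boronic ester 23 (not isolated)
Conditions: BrCH2Cl (3 equiv), n-BuLi (2.5 equiv, dropwise), THF, −78 °C → rt; then 3 M NaOH, 30 % H2O2, 0 °C → rt
Reagents that add atoms: bromochloromethane, ClCBr; hydrogen peroxide, OO
Why: Matteson homologation followed by boronate oxidation: chloromethyllithium adds to boron, the stereogenic carbon migrates with retention as chloride leaves, and oxidation then occurs at the new primary C–B bond, so the configuration at C3 is carried through unchanged.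

Step 13
Reactants: 24 (2R)-3-[2-chloro-4-(methoxymethoxy)phenyl]-2-[2-methoxy-3,4-bis(methoxymethoxy)-5-(2-methylbut-3-en-2-yl)phenyl]propan-1-ol
Product: 25 (3R)-3-[2-methoxy-3,4-bis(methoxymethoxy)-5-(2-methylbut-3-en-2-yl)phenyl]-7-(methoxymethoxy)-3,4-dihydro-2H-chromene
Conditions: [Pd(allyl)Cl]2 (2 mol %), RockPhos [2-(di-tert-butylphosphino)-3-methoxy-6-methyl-2',4',6'-triisopropylbiphenyl] (5 mol %), Cs2CO3 (1.5 equiv), toluene, 90 °C
Reagents that add atoms: none
Why: Intramolecular Buchwald–Hartwig-type C–O coupling: oxidative addition into the aryl chloride, alkoxide binding and reductive elimination from the bulky biarylphosphine complex close six-membered ring C faster than β-hydride elimination, and no bond to C3 is touched.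

Step 14
Reactants: 25 (3R)-3-[2-methoxy-3,4-bis(methoxymethoxy)-5-(2-methylbut-3-en-2-yl)phenyl]-7-(methoxymethoxy)-3,4-dihydro-2H-chromene
Product: 26 4-[(3R)-7-hydroxy-3,4-dihydro-2H-chromen-3-yl]-3-methoxy-6-(2-methylbut-3-en-2-yl)benzene-1,2-diol (target)
Conditions: HCl (1.25 M in MeOH), MeOH–THF, degassed, rt → 40 °C
Reagents that add atoms: none
Why: Acid-catalysed acetal exchange with methanol (MOM cleavage) frees the three phenols under conditions too mild to protonate the monosubstituted alkene, and C3 has no pathway for epimerisation.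

Compound list
1 | methyl 3,3-dimethylpent-4-enoate | C=CC(C)(C)CC(=O)OC | starting material
2 | [(1-methoxy-3,3-dimethylpenta-1,4-dien-1-yl)oxy]trimethylsilane | C=CC(C)(C)C=C(OC)O[Si](C)(C)C | intermediate
3 | methyl glycolate | COC(=O)CO | starting material
4 | methyl 2-(methoxymethoxy)acetate | COCOCC(=O)OC | intermediate
5 | N-methoxy-2-(methoxymethoxy)-N-methylacetamide | COCOCC(=O)N(C)OC | intermediate
6 | 1-(methoxymethoxy)but-3-en-2-one | C=CC(=O)COCOC | intermediate
7 | methyl 6-(methoxymethoxy)-2-(2-methylbut-3-en-2-yl)-5-(trimethylsilyloxy)hex-4-enoate (racemic) | C=CC(C)(C)C(CC=C(COCOC)O[Si](C)(C)C)C(=O)OC | intermediate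
8 | methyl 6-(methoxymethoxy)-2-(2-methylbut-3-en-2-yl)-5-oxohexanoate (racemic) | C=CC(C)(C)C(CCC(=O)COCOC)C(=O)OC | intermediate
9 | 2-(methoxymethoxy)-4-(2-methylbut-3-en-2-yl)cyclohexane-1,3-dione (enolised, racemic) | C=CC(C)(C)C1CCC(=O)C(OCOC)C1=O | intermediate
10 | 3-(methoxymethoxy)-5-(2-methylbut-3-en-2-yl)-2,4-bis(trimethylsilyloxy)cyclohexa-1,3-diene (racemic) | C=CC(C)(C)C1CC=C(O[Si](C)(C)C)C(OCOC)=C1O[Si](C)(C)C | intermediate
11 | 2-(methoxymethoxy)-4-(2-methylbut-3-en-2-yl)-1,3-bis(trimethylsilyloxy)benzene | C=CC(C)(C)c1ccc(O[Si](C)(C)C)c(OCOC)c1O[Si](C)(C)C | intermediate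
12 | 2-(methoxymethoxy)-4-(2-methylbut-3-en-2-yl)benzene-1,3-diol | C=CC(C)(C)c1ccc(O)c(OCOC)c1O | intermediate
13 | 3-methoxy-2-(methoxymethoxy)-6-(2-methylbut-3-en-2-yl)phenol | C=CC(C)(C)c1ccc(OC)c(OCOC)c1O | intermediate
14 | 4-bromo-3-methoxy-2-(methoxymethoxy)-6-(2-methylbut-3-en-2-yl)phenol | C=CC(C)(C)c1cc(Br)c(OC)c(OCOC)c1O | intermediate
15 | 1-bromo-2-methoxy-3,4-bis(methoxymethoxy)-5-(2-methylbut-3-en-2-yl)benzene | C=CC(C)(C)c1cc(Br)c(OC)c(OCOC)c1OCOC | intermediate
16 | 4-bromo-3-chlorophenol | Oc1ccc(Br)c(Cl)c1 | starting material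
17 | 1-bromo-2-chloro-4-(methoxymethoxy)benzene | COCOc1ccc(Br)c(Cl)c1 | intermediate
18 | vinylboronic acid pinacol ester | C=CB1OC(C)(C)C(C)(C)O1 | starting material
19 | [2-methoxy-3,4-bis(methoxymethoxy)-5-(2-methylbut-3-en-2-yl)phenyl]lithium | C=CC(C)(C)c1cc([Li])c(OC)c(OCOC)c1OCOC | intermediate
20 | lithium [2-methoxy-3,4-bis(methoxymethoxy)-5-(2-methylbut-3-en-2-yl)phenyl](pinacolato)(vinyl)borate | C=CC(C)(C)c1cc([B-]2(C=C)OC(C)(C)C(C)(C)O2)c(OC)c(OCOC)c1OCOC.[Li+] | intermediate
21 | 2-{(1R)-2-[2-chloro-4-(methoxymethoxy)phenyl]-1-[2-methoxy-3,4-bis(methoxymethoxy)-5-(2-methylbut-3-en-2-yl)phenyl]ethyl}-4,4,5,5-tetramethyl-1,3,2-dioxaborolane | C=CC(C)(C)c1cc([C@@H](Cc2ccc(OCOC)cc2Cl)B2OC(C)(C)C(C)(C)O2)c(OC)c(OCOC)c1OCOC | intermediate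
22 | lithium (chloromethyl){(1R)-2-[2-chloro-4-(methoxymethoxy)phenyl]-1-[2-methoxy-3,4-bis(methoxymethoxy)-5-(2-methylbut-3-en-2-yl)phenyl]ethyl}(pinacolato)borate | C=CC(C)(C)c1cc([C@@H](Cc2ccc(OCOC)cc2Cl)[B-]2(CCl)OC(C)(C)C(C)(C)O2)c(OC)c(OCOC)c1OCOC.[Li+] | intermediate
23 | 2-{(2R)-3-[2-chloro-4-(methoxymethoxy)phenyl]-2-[2-methoxy-3,4-bis(methoxymethoxy)-5-(2-methylbut-3-en-2-yl)phenyl]propyl}-4,4,5,5-tetramethyl-1,3,2-dioxaborolane | C=CC(C)(C)c1cc([C@@H](Cc2ccc(OCOC)cc2Cl)CB2OC(C)(C)C(C)(C)O2)c(OC)c(OCOC)c1OCOC | intermediate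
24 | (2R)-3-[2-chloro-4-(methoxymethoxy)phenyl]-2-[2-methoxy-3,4-bis(methoxymethoxy)-5-(2-methylbut-3-en-2-yl)phenyl]propan-1-ol | C=CC(C)(C)c1cc([C@@H](Cc2ccc(OCOC)cc2Cl)CO)c(OC)c(OCOC)c1OCOC | intermediate
25 | (3R)-3-[2-methoxy-3,4-bis(methoxymethoxy)-5-(2-methylbut-3-en-2-yl)phenyl]-7-(methoxymethoxy)-3,4-dihydro-2H-chromene | C=CC(C)(C)c1cc([C@@H]2COc3cc(OCOC)ccc3C2)c(OC)c(OCOC)c1OCOC | intermediate
26 | 4-[(3R)-7-hydroxy-3,4-dihydro-2H-chromen-3-yl]-3-methoxy-6-(2-methylbut-3-en-2-yl)benzene-1,2-diol | C=CC(C)(C)c1cc([C@@H]2COc3cc(O)ccc3C2)c(OC)c(O)c1O | target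

Total step count: 14. Longest linear sequence: 12 steps (3 to 26 through steps 2–9 and 11–14).

Steps most likely to fail

Step 5.
- **What may go wrong:**
  - chain growth, in which the freshly formed silyl enol ether adds to more vinyl ketone;
  - attack at the carbonyl carbon instead of the terminus;
  - a ring closure so slow at the crowded ester that cleavage back to the components competes.
- **Fallback (sets out from 5 and 1, returns at 9):** the catalytic silyl-transfer addition is replaced by a stoichiometric lithium enolate addition to an α-silyl vinyl ketone, whose silicon stabilises the adduct carbanion and blocks chain growth. The open-chain compound is then isolated before closure.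
- Amide 5 and [1-(trimethylsilyl)vinyl]magnesium bromide (THF, −78 → 0 °C) should give 1-(methoxymethoxy)-3-(trimethylsilyl)but-3-en-2-one F1.
- Ester 1, deprotonated with LiN(i-Pr)2 (THF, −78 °C), adds to it to give methyl 6-(methoxymethoxy)-2-(2-methylbut-3-en-2-yl)-5-oxo-4-(trimethylsilyl)hexanoate F2.
- NaOMe in MeOH at reflux then removes the silyl group and effects the Dieckmann closure to 9.

Step 6.
- **What may go wrong:**
  - incomplete second enolisation, so that the oxidant meets a mono-enol ether;
  - over-oxidation of the electron-rich arene once it has formed;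
  - acid-induced loss of the MOM group during the oxidation.
- **Fallback (sets out from 9, returns at 12):** selenoxide elimination replaces hydride abstraction.
- Double deprotonation of 9 (LiN(i-Pr)2, 2.2 equiv, THF–DMPU) and selenenylation at the open C1' with PhSeCl (−78 °C) should give 2-(methoxymethoxy)-4-(2-methylbut-3-en-2-yl)-6-(phenylselanyl)cyclohexane-1,3-dione F3.
- H2O2 and pyridine in CH2Cl2 at 0 °C oxidise it to the corresponding selenoxide F4.
- The selenoxide undergoes syn-elimination toward C6', and the resulting enedione tautomerises to 12.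

Step 11.
- **What may go wrong:**
  - halide poisoning of the cationic palladium intermediate;
  - direct transfer of the vinyl or aryl group from boron to palladium (a Suzuki-type leak);
  - eroded facial selectivity, because both aryl partners carry ortho substituents.
- **Fallback (sets out from 15, returns at 24):** auxiliary-controlled enolate alkylation (Evans alkylation) replaces asymmetric catalysis.
- **Ring B imide:**
  - Negishi-type coupling of 15 with the Reformatsky reagent BrZnCH2CO2Et (Pd2(dba)3, XPhos, THF, 60 °C) should give ethyl 2-[2-methoxy-3,4-bis(methoxymethoxy)-5-(2-methylbut-3-en-2-yl)phenyl]acetate F5.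
  - LiOH (THF–H2O) gives the arylacetic acid F6.
  - Pivaloyl chloride and Et3N give the mixed pivalic anhydride F7.
  - This acylates lithiated (R)-4-benzyl-1,3-oxazolidin-2-one to the N-acyl oxazolidinone F8.
- **Ring A electrophile, from commercial 2-chloro-4-hydroxybenzaldehyde:**
  - MOMCl and i-Pr2NEt give 2-chloro-4-(methoxymethoxy)benzaldehyde F9.
  - NaBH4 gives [2-chloro-4-(methoxymethoxy)phenyl]methanol F10.
  - CBr4 and PPh3 (Appel reaction) give 1-(bromomethyl)-2-chloro-4-(methoxymethoxy)benzene F11.
- **Union and return:**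
  - NaN(SiMe3)2 (THF, −78 °C) converts F8 into its chelated Z-enolate, which F11 alkylates on the face away from the auxiliary benzyl group to give the (2R)-alkylated imide F12.
  - LiBH4 (Et2O, MeOH, 0 °C) removes the auxiliary reductively and gives 24.

Further compounds
F1 | step 5 | 1-(methoxymethoxy)-3-(trimethylsilyl)but-3-en-2-one | C=C([Si](C)(C)C)C(=O)COCOC
F2 | step 5 | methyl 6-(methoxymethoxy)-2-(2-methylbut-3-en-2-yl)-5-oxo-4-(trimethylsilyl)hexanoate | C=CC(C)(C)C(CC([Si](C)(C)C)C(=O)COCOC)C(=O)OC
F3 | step 6 | 2-(methoxymethoxy)-4-(2-methylbut-3-en-2-yl)-6-(phenylselanyl)cyclohexane-1,3-dione | C=CC(C)(C)C1CC([Se]c2ccccc2)C(=O)C(OCOC)C1=O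
F4 | step 6 | 2-(methoxymethoxy)-4-(2-methylbut-3-en-2-yl)-6-(phenylseleninyl)cyclohexane-1,3-dione | C=CC(C)(C)C1CC([Se](=O)c2ccccc2)C(=O)C(OCOC)C1=O
F5 | step 11 | ethyl 2-[2-methoxy-3,4-bis(methoxymethoxy)-5-(2-methylbut-3-en-2-yl)phenyl]acetate | C=CC(C)(C)c1cc(CC(=O)OCC)c(OC)c(OCOC)c1OCOC
F6 | step 11 | 2-[2-methoxy-3,4-bis(methoxymethoxy)-5-(2-methylbut-3-en-2-yl)phenyl]acetic acid | C=CC(C)(C)c1cc(CC(=O)O)c(OC)c(OCOC)c1OCOC
F7 | step 11 | 2-[2-methoxy-3,4-bis(methoxymethoxy)-5-(2-methylbut-3-en-2-yl)phenyl]acetic pivalic anhydride | C=CC(C)(C)c1cc(CC(=O)OC(=O)C(C)(C)C)c(OC)c(OCOC)c1OCOC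
F8 | step 11 | (4R)-4-benzyl-3-{2-[2-methoxy-3,4-bis(methoxymethoxy)-5-(2-methylbut-3-en-2-yl)phenyl]acetyl}-1,3-oxazolidin-2-one | C=CC(C)(C)c1cc(CC(=O)N2[C@H](Cc3ccccc3)COC2=O)c(OC)c(OCOC)c1OCOC
F9 | step 11 | 2-chloro-4-(methoxymethoxy)benzaldehyde | COCOc1ccc(C=O)c(Cl)c1
F10 | step 11 | [2-chloro-4-(methoxymethoxy)phenyl]methanol | COCOc1ccc(CO)c(Cl)c1
F11 | step 11 | 1-(bromomethyl)-2-chloro-4-(methoxymethoxy)benzene | COCOc1ccc(CBr)c(Cl)c1
F12 | step 11 | (4R)-4-benzyl-3-{(2R)-3-[2-chloro-4-(methoxymethoxy)phenyl]-2-[2-methoxy-3,4-bis(methoxymethoxy)-5-(2-methylbut-3-en-2-yl)phenyl]propanoyl}-1,3-oxazolidin-2-one | C=CC(C)(C)c1cc([C@@H](Cc2ccc(OCOC)cc2Cl)C(=O)N2[C@H](Cc3ccccc3)COC2=O)c(OC)c(OCOC)c1OCOC
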